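**Retrosynthetic overview**
1. Target 12 ⇐ heptabenzyl ether 11 (one global hydrogenolysis at the end).
2. 11 ⇐ 10 ⇐ 9: both pyranone rings are cut at O1–C2 (intramolecular oxa-Michael retron). Forward, ring C of the 3-linked eriodictyol unit (unit E) closes first and sets its C2/C3; ring C of the 8-linked naringenin unit (unit N) closes second and sets its C2.
3. 9 ⇐ diketone 5 + aldehydes 6 and 8 (two aldol condensations). All four benzene rings are bought, and every C–C bond is made before any stereocentre exists.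
4. 5 ⇐ acetophenone 1 used twice: ortho-iodide 2 + silyl enol ether 3 (Pd α-arylation gives the CH2–aryl bond that becomes the C3(E)–C8(N) link).

Assumption: 1, 6 and 8 are bought as catalogue benzyl ethers, and the first runs fix which pseudo-enantiomer of the catalyst gives the 2R sense in step 5 and which the 2S sense in step 6.

**Step 1**
Reactants: 1 1-[2,4-bis(benzyloxy)-6-hydroxyphenyl]ethan-1-one
Product: 2 1-[4,6-bis(benzyloxy)-2-hydroxy-3-iodophenyl]ethan-1-one
Conditions: NIS (1.05 equiv), TsOH·H2O (10 mol %), MeCN–CH2Cl2, 0 °C → rt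
Reagents that add atoms: N-iodosuccinimide, O=C1CCC(=O)N1I
Why: Electrophilic aromatic iodination goes to C3, the only free position ortho to the phenol (C5 is para to OH and wedged between two benzyloxy groups), as is known for the 4,6-dimethyl ether of phloroacetophenone; no stereocentre is formed.

**Step 2**
Reactants: 1 1-[2,4-bis(benzyloxy)-6-hydroxyphenyl]ethan-1-one; 2 1-[4,6-bis(benzyloxy)-2-hydroxy-3-iodophenyl]ethan-1-one
Product: 5 2-[3-acetyl-4,6-bis(benzyloxy)-2-hydroxyphenyl]-1-[2,4-bis(benzyloxy)-6-hydroxyphenyl]ethan-1-one, via bis-silyl enol ether 3 (not isolated), via aryl silyl ether 4 (not isolated)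
Conditions: 1 (2.2 equiv), TMSOTf, Et3N, toluene, 0 °C → rt, ammonium salt layer removed; then 2, Pd(OAc)2 (5 mol %), P(t-Bu)3 (10 mol %), Bu3SnF, toluene, 85 °C; then AcOH–THF–H2O, rt
Reagents that add atoms: trimethylsilyl trifluoromethanesulfonate, C[Si](C)(C)OS(=O)(=O)C(F)(F)F (gives the silicon of 3 and 4 only; nothing from it stays in 5)
Why: Soft enolisation turns the methyl ketone of 1 into its silyl enol ether, which is arylated at the terminal carbon by 2 under palladium catalysis with Bu3SnF as activator (Kuwajima–Urabe-type α-arylation of a methyl ketone), neutral conditions under which the acetyl group of 2 is not enolised so that only the cross-coupled ketone forms (the excess of 3 covers loss to the free phenol of 2); no stereocentre is formed.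

**Step 3**
Reactants: 5 2-[3-acetyl-4,6-bis(benzyloxy)-2-hydroxyphenyl]-1-[2,4-bis(benzyloxy)-6-hydroxyphenyl]ethan-1-one; 6 4-(benzyloxy)benzaldehyde
Product: 7 (2E)-1-[4,6-bis(benzyloxy)-2-hydroxy-3-{2-[2,4-bis(benzyloxy)-6-hydroxyphenyl]-2-oxoethyl}phenyl]-3-[4-(benzyloxy)phenyl]prop-2-en-1-one
Conditions: 6 (1.05 equiv), KOH (50 % aq., 8 equiv), EtOH–THF, 0 °C → rt; then cold 1 M HCl
Reagents that add atoms: none
Why: Claisen–Schmidt aldol condensation in which the unhindered methyl ketone enolate adds to 6 and dehydrates by E1cB to the E enone, whereas the ketone methylene flanked by two ortho,ortho'-disubstituted rings does not compete at room temperature with one equivalent of aldehyde, and the strong base keeps the product as the open-chain phenoxide; no stereocentre is formed.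

**Step 4**
Reactants: 7 (2E)-1-[4,6-bis(benzyloxy)-2-hydroxy-3-{2-[2,4-bis(benzyloxy)-6-hydroxyphenyl]-2-oxoethyl}phenyl]-3-[4-(benzyloxy)phenyl]prop-2-en-1-one; 8 3,4-bis(benzyloxy)benzaldehyde
Product: 9 (2E)-1-[2,4-bis(benzyloxy)-6-hydroxyphenyl]-2-{4,6-bis(benzyloxy)-2-hydroxy-3-[(2E)-3-[4-(benzyloxy)phenyl]prop-2-enoyl]phenyl}-3-[3,4-bis(benzyloxy)phenyl]prop-2-en-1-one
Conditions: 8 (3 equiv), KOH (50 % aq., 10 equiv), EtOH–THF, 50 °C, 48 h; then poured into 1 M HCl at 0 °C
Reagents that add atoms: none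
Why: Second Claisen–Schmidt condensation, now forced at the doubly benzylic ketone methylene with excess aldehyde and heat; in excess hydroxide both enones stay open as phenoxides (ring closure is reversed by E1cB), the thermodynamically preferred E isomer results (planar cinnamoyl unit, α-aryl ring orthogonal), and the cold inverse quench gives the neutral bis-enone before it can cyclise; no stereocentre is formed.

**Step 5**
Reactants: 9 (2E)-1-[2,4-bis(benzyloxy)-6-hydroxyphenyl]-2-{4,6-bis(benzyloxy)-2-hydroxy-3-[(2E)-3-[4-(benzyloxy)phenyl]prop-2-enoyl]phenyl}-3-[3,4-bis(benzyloxy)phenyl]prop-2-en-1-one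
Product: 10 (2R,3S)-5,7-bis(benzyloxy)-3-{4,6-bis(benzyloxy)-2-hydroxy-3-[(2E)-3-[4-(benzyloxy)phenyl]prop-2-enoyl]phenyl}-2-[3,4-bis(benzyloxy)phenyl]-2,3-dihydro-4H-chromen-4-one
Conditions: squaramide of 9-amino-9-deoxy-epi-quinidine or -epi-quinine and 3,5-bis(trifluoromethyl)aniline (10 mol %, pseudo-enantiomer chosen for 2R), toluene, 4 Å MS, −20 °C
Reagents that add atoms: none
Why: Proposed new method: a cinchona squaramide closes an unactivated 2'-hydroxy-α-arylchalcone by enantioselective 6-endo oxa-Michael addition — the quinuclidine nitrogen takes the proton of the chelated phenol, the two squaramide N–H bonds hold the enone carbonyl, and the resulting ion pair delivers the phenoxide oxygen to one face of C-β so that C2 (R) is fixed in the C–O bond-forming step, while C3, an acidic α-aryl ketone position, is then equilibrated by the same amine through the enol to the diequatorial trans (3S) arrangement; the twisted, strained α-aryl enone closes far more readily than the ordinary chalcone of unit N (which needs heat even with acetate), so only ring C of unit E forms at −20 °C, and no achiral base is present to give a background reaction; the closest known reaction is the cinchona-thiourea-catalysed oxa-Michael cyclisation of alkylidene β-ketoesters to flavanones, which relies on an extra ester for activation and has not been shown for α-aryl enones or for setting two adjacent centres.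

**Step 6**
Reactants: 10 (2R,3S)-5,7-bis(benzyloxy)-3-{4,6-bis(benzyloxy)-2-hydroxy-3-[(2E)-3-[4-(benzyloxy)phenyl]prop-2-enoyl]phenyl}-2-[3,4-bis(benzyloxy)phenyl]-2,3-dihydro-4H-chromen-4-one
Product: 11 (2R,3S)-5,7-bis(benzyloxy)-3-{(2S)-5,7-bis(benzyloxy)-2-[4-(benzyloxy)phenyl]-4-oxo-3,4-dihydro-2H-chromen-8-yl}-2-[3,4-bis(benzyloxy)phenyl]-2,3-dihydro-4H-chromen-4-one
Conditions: squaramide of 9-amino-9-deoxy-epi-quinidine or -epi-quinine and 3,5-bis(trifluoromethyl)aniline (20 mol %, pseudo-enantiomer chosen for 2S in unit N), toluene, 4 Å MS, 30 °C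
Reagents that add atoms: none
Why: Proposed new method: the squaramide applies the same phenoxide-delivery mechanism to the remaining 2'-hydroxy-6'-benzyloxychalcone and sets C2 of unit N (S) in the C–O bond-forming step, the 6'-alkoxy group making ring closure thermodynamically downhill so that the neutral flavanone does not reopen under the weak amine, while unit E is left alone because its trans arrangement is the thermodynamic one; the closest known reaction is again the thiourea-catalysed oxa-Michael cyclisation of ester-activated alkylidene β-ketoesters, here extended to a chalcone without the activating ester.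

**Step 7**
Reactants: 11 (2R,3S)-5,7-bis(benzyloxy)-3-{(2S)-5,7-bis(benzyloxy)-2-[4-(benzyloxy)phenyl]-4-oxo-3,4-dihydro-2H-chromen-8-yl}-2-[3,4-bis(benzyloxy)phenyl]-2,3-dihydro-4H-chromen-4-one
Product: 12 (2R,3S)-2-(3,4-dihydroxyphenyl)-5,7-dihydroxy-3-[(2S)-5,7-dihydroxy-2-(4-hydroxyphenyl)-4-oxo-3,4-dihydro-2H-chromen-8-yl]-2,3-dihydro-4H-chromen-4-one
Conditions: H2 (1 atm), 10 % Pd/C, EtOAc–MeOH, rt, stopped after uptake of 7 equiv
Reagents that add atoms: none
Why: Hydrogenolysis of the seven benzyl ethers over palladium under neutral conditions frees all phenols without acid or base that could open a pyranone ring, so the three stereocentres are untouched.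

**Compound list**
1 | 1-[2,4-bis(benzyloxy)-6-hydroxyphenyl]ethan-1-one | CC(=O)c1c(O)cc(OCc2ccccc2)cc1OCc1ccccc1 | starting material
2 | 1-[4,6-bis(benzyloxy)-2-hydroxy-3-iodophenyl]ethan-1-one | CC(=O)c1c(O)c(I)c(OCc2ccccc2)cc1OCc1ccccc1 | intermediate
3 | {[1-(2,4-bis(benzyloxy)-6-[(trimethylsilyl)oxy]phenyl)ethenyl]oxy}(trimethyl)silane (bis-silyl enol ether of 1) | C=C(O[Si](C)(C)C)c1c(O[Si](C)(C)C)cc(OCc2ccccc2)cc1OCc1ccccc1 | intermediate
4 | 2-[3-acetyl-4,6-bis(benzyloxy)-2-hydroxyphenyl]-1-{2,4-bis(benzyloxy)-6-[(trimethylsilyl)oxy]phenyl}ethan-1-one (aryl silyl ether of 5) | CC(=O)c1c(O)c(CC(=O)c2c(O[Si](C)(C)C)cc(OCc3ccccc3)cc2OCc2ccccc2)c(OCc2ccccc2)cc1OCc1ccccc1 | intermediate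
5 | 2-[3-acetyl-4,6-bis(benzyloxy)-2-hydroxyphenyl]-1-[2,4-bis(benzyloxy)-6-hydroxyphenyl]ethan-1-one | CC(=O)c1c(O)c(CC(=O)c2c(O)cc(OCc3ccccc3)cc2OCc2ccccc2)c(OCc2ccccc2)cc1OCc1ccccc1 | intermediate
6 | 4-(benzyloxy)benzaldehyde | O=Cc1ccc(OCc2ccccc2)cc1 | starting material
7 | (2E)-1-[4,6-bis(benzyloxy)-2-hydroxy-3-{2-[2,4-bis(benzyloxy)-6-hydroxyphenyl]-2-oxoethyl}phenyl]-3-[4-(benzyloxy)phenyl]prop-2-en-1-one | O=C(/C=C/c1ccc(OCc2ccccc2)cc1)c1c(O)c(CC(=O)c2c(O)cc(OCc3ccccc3)cc2OCc2ccccc2)c(OCc2ccccc2)cc1OCc1ccccc1 | intermediate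
8 | 3,4-bis(benzyloxy)benzaldehyde | O=Cc1ccc(OCc2ccccc2)c(OCc2ccccc2)c1 | starting material
9 | (2E)-1-[2,4-bis(benzyloxy)-6-hydroxyphenyl]-2-{4,6-bis(benzyloxy)-2-hydroxy-3-[(2E)-3-[4-(benzyloxy)phenyl]prop-2-enoyl]phenyl}-3-[3,4-bis(benzyloxy)phenyl]prop-2-en-1-one | O=C(/C=C/c1ccc(OCc2ccccc2)cc1)c1c(O)c(/C(=C\c2ccc(OCc3ccccc3)c(OCc3ccccc3)c2)C(=O)c2c(O)cc(OCc3ccccc3)cc2OCc2ccccc2)c(OCc2ccccc2)cc1OCc1ccccc1 | intermediate
10 | (2R,3S)-5,7-bis(benzyloxy)-3-{4,6-bis(benzyloxy)-2-hydroxy-3-[(2E)-3-[4-(benzyloxy)phenyl]prop-2-enoyl]phenyl}-2-[3,4-bis(benzyloxy)phenyl]-2,3-dihydro-4H-chromen-4-one | O=C(/C=C/c1ccc(OCc2ccccc2)cc1)c1c(O)c([C@@H]2C(=O)c3c(OCc4ccccc4)cc(OCc4ccccc4)cc3O[C@H]2c2ccc(OCc3ccccc3)c(OCc3ccccc3)c2)c(OCc2ccccc2)cc1OCc1ccccc1 | intermediate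
11 | (2R,3S)-5,7-bis(benzyloxy)-3-{(2S)-5,7-bis(benzyloxy)-2-[4-(benzyloxy)phenyl]-4-oxo-3,4-dihydro-2H-chromen-8-yl}-2-[3,4-bis(benzyloxy)phenyl]-2,3-dihydro-4H-chromen-4-one | O=C1C[C@@H](c2ccc(OCc3ccccc3)cc2)Oc2c1c(OCc1ccccc1)cc(OCc1ccccc1)c2[C@@H]1C(=O)c2c(OCc3ccccc3)cc(OCc3ccccc3)cc2O[C@H]1c1ccc(OCc2ccccc2)c(OCc2ccccc2)c1 | intermediate
12 | (2R,3S)-2-(3,4-dihydroxyphenyl)-5,7-dihydroxy-3-[(2S)-5,7-dihydroxy-2-(4-hydroxyphenyl)-4-oxo-3,4-dihydro-2H-chromen-8-yl]-2,3-dihydro-4H-chromen-4-one | O=C1C[C@@H](c2ccc(O)cc2)Oc2c1c(O)cc(O)c2[C@@H]1C(=O)c2c(O)cc(O)cc2O[C@H]1c1ccc(O)c(O)c1 | target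

**Step count**
Total steps: 7. Longest linear sequence: 7 (1 → 2 → 5 → 7 → 9 → 10 → 11 → 12; compound 1 enters twice in step 2).

Because the two units are set in separate steps, a wrong configuration from step 5 or step 6 gives a diastereomer of 11, which is removed on silica or by crystallisation. Only the doubly wrong isomer is the enantiomer, and its share is the product of the two minor fractions (about 0.3 % for two steps of 90 % ee).

**Three steps most likely to fail**

Step 4 (forced aldol condensation at the hindered methylene). The enolate carbon sits between two ortho,ortho'-disubstituted rings and may react too slowly, or the first chalcone may scramble by retro-aldol at 50 °C. The fallback sets out from 7 and comes back at 9. Compounds 7 and 8 are heated with piperidine in EtOH, a Knoevenagel condensation through the iminium ion of 8 in which the α-aryl enone is trapped by oxa-Michael ring closure as it forms, which pulls the unfavourable aldol equilibrium; the chalcone of unit N closes as well. This gives the stereoisomer mixture of the doubly ring-closed heptabenzyl ether F1. F1 is then treated with excess KOH in EtOH–THF, which reopens both chromanones by E1cB to the bis-phenoxide, and an inverse quench into cold acid gives 9.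

Step 5 (proposed new method). The closure may be slow or poorly selective, or may not discriminate between the two enones. The fallback uses known chemistry, sets out from 9 and comes back at 10. Ring C of unit E is closed without chiral control (Et3N 20 mol %, CH2Cl2, rt; ordinary base-mediated oxa-Michael addition, trans by equilibration, the chalcone of unit N staying open). This gives racemic 10, that is 10 together with its mirror image ent-10 F2. The two are separated by preparative chromatography on a chiral stationary phase (immobilised amylose carbamate, supercritical CO2–MeOH), and F2 is returned to 9 by KOH ring opening for another pass.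

Step 6 (proposed new method, second use). The unactivated chalcone may close slowly or with low selectivity, and long exposure to the amine could partly reopen unit E. The fallback uses known chemistry, sets out from 10 and comes back at 11. NaOAc in EtOH–THF at reflux, the standard closure of 2'-hydroxy-6'-alkoxychalcones, gives 11 and the unit-N C2 epimer of 11 F3 in about equal amounts. Since unit E is already enantiopure, these are diastereomers and are separated on silica or by crystallisation.

**Further compounds**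
F1 | step 4 | 5,7-bis(benzyloxy)-3-{5,7-bis(benzyloxy)-2-[4-(benzyloxy)phenyl]-4-oxo-3,4-dihydro-2H-chromen-8-yl}-2-[3,4-bis(benzyloxy)phenyl]-2,3-dihydro-4H-chromen-4-one, mixture of stereoisomers (configuration not defined) | O=C1CC(c2ccc(OCc3ccccc3)cc2)Oc2c1c(OCc1ccccc1)cc(OCc1ccccc1)c2C1C(=O)c2c(OCc3ccccc3)cc(OCc3ccccc3)cc2OC1c1ccc(OCc2ccccc2)c(OCc2ccccc2)c1
F2 | step 5 | (2S,3R)-5,7-bis(benzyloxy)-3-{4,6-bis(benzyloxy)-2-hydroxy-3-[(2E)-3-[4-(benzyloxy)phenyl]prop-2-enoyl]phenyl}-2-[3,4-bis(benzyloxy)phenyl]-2,3-dihydro-4H-chromen-4-one (ent-10) | O=C(/C=C/c1ccc(OCc2ccccc2)cc1)c1c(O)c([C@H]2C(=O)c3c(OCc4ccccc4)cc(OCc4ccccc4)cc3O[C@@H]2c2ccc(OCc3ccccc3)c(OCc3ccccc3)c2)c(OCc2ccccc2)cc1OCc1ccccc1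
F3 | step 6 | (2R,3S)-5,7-bis(benzyloxy)-3-{(2R)-5,7-bis(benzyloxy)-2-[4-(benzyloxy)phenyl]-4-oxo-3,4-dihydro-2H-chromen-8-yl}-2-[3,4-bis(benzyloxy)phenyl]-2,3-dihydro-4H-chromen-4-one (unit-N C2 epimer of 11) | O=C1C[C@H](c2ccc(OCc3ccccc3)cc2)Oc2c1c(OCc1ccccc1)cc(OCc1ccccc1)c2[C@@H]1C(=O)c2c(OCc3ccccc3)cc(OCc3ccccc3)cc2O[C@H]1c1ccc(OCc2ccccc2)c(OCc2ccccc2)c1
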